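Readings and results were generated by integration on assumed constants, noise included.

After 3.00 min the earlier runs alder, elm and oak change slowly, and the asked time 8.0 min lies later still, so I read that pace first.

| setting | alder | elm | oak | eta | zeta | alpha | delta |
|---|---|---|---|---|---|---|---|
| starting material | 0.050 M | 0.050 M | 0.050 M | 0.050 M | 0.050 M | 0.050 M | 0.050 M |
| catalyst | 0.61 mol% | 1.7 mol% | 3.5 mol% | 0.8 mol% | 1.2 mol% | 2 mol% | 3 mol% |
| remark | run made earlier | run made earlier | run made earlier |  |  |  |  |
| time |  |  |  | 8.0 min | 8.0 min | 8.0 min | 8.0 min |

| run | time / min | target / % | starting material / % |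
|---|---|---|---|
| alder | 0.417 | 33 | 57 |
| alder | 0.833 | 37 | 37 |
| alder | 1.50 | 30 | 24 |
| alder | 3.00 | 14 | 12 |
| alder | 6.00 | 4 | 2 |
| elm | 1.00 | 37 | 31 |
| elm | 2.50 | 21 | 14 |
| elm | 3.00 | 16 | 8 |
| elm | 5.00 | 8 | 5 |
| elm | 6.00 | 5 | 1 |
| oak | 0.417 | 35 | 60 |
| oak | 0.833 | 36 | 36 |
| oak | 1.50 | 33 | 23 |
| oak | 3.00 | 17 | 10 |
| oak | 6.00 | 3 | 2 |

(standard deviation of a reading: 1.5 percentage points)

- "hardly changes" means that all values lie within two and a half points (for a concentration: within two and a half percent of the largest)

- [target] at the end for eta, zeta, alpha, delta, in this order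
- how the row runs (rises all the way / hardly changes / rises, then falls / falls all the way / falls, then rises)

Oak carries 5.74 times the loading of alder, yet at 3.00 min they hold 14% and 17% of target. That gap is no clear signal against the scatter, so I sum alder, elm and oak at 3.00 min and again at 6.00 min. Late on, both columns look like a pseudo-first-order decay, which gives me two separate ways to one rate.

From the target column:

0.455 min⁻¹

From the starting-material column:

0.597 min⁻¹

They part. At 6.00 min the starting material reads 2%, 1% and 2% against a scatter of 1.5 percentage points, while target reads 4%, 5% and 3%. The second rate therefore hangs on readings close to their noise, and I keep the first. From it I take the tail half-life, the time target needs to halve late in a run, as read from these scattered readings: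

1.52 min

Carrying the mean target at 6.00 min forward to 8.0 min gives

1.61% of the charge, or 8.05 × 10⁻⁴ M,

and I see no loading effect above the scatter of the readings, so I expect this value in each new flask.

The forecast stands at 8.000 × 10⁻⁴ M for each flask and reads hardly changes: “the row should stay flat”.

Eta ends at 9.88 × 10⁻⁴ M and delta at 9.40 × 10⁻⁴ M, so the row falls all the way. Eta's target, 1.98% of the charge, stands higher than my 1.61%.

    target → over-reaction product (k = 0.0139 s⁻¹)
    target + catalyst ⇌ isomer of the product + catalyst, rate k2*[catalyst]*[target] forward; the back reaction follows from the equilibrium constant (K = 0.270, k = 9.86 L mol⁻¹ s⁻¹)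
    starting material ⇌ target (K = 2.52, k = 0.0249 s⁻¹)

In eta, the half-life of target by the step to over-reaction product, 0.83 min, is shorter than the 2.9 min of its forward step to the isomer of the product. Starting instead from delta's 11.1% of target at 4.00 min, the tail half-life gives 1.79% at 8.00 min, and delta holds 1.88%.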